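# Total synthesis proposal for CNP0000244.0 (target 15)

**Atom labels.** The naphthalene is numbered C1 (bears ring C), C2 (bears the benzyl group), C3 (OH), C4 (H), C4a, C5 (OMe), C6 (OH), C7 (OMe), C8 (H), C8a.
- Ring A is C4a–C5–C6–C7–C8–C8a.
- Ring B is C1–C2–C3–C4–C4a–C8a.
- Ring C is the 4-hydroxy-2-methoxyphenyl group (C1′–C6′).
- Ring D is the 3,4-dihydroxyphenyl ring of the benzyl group (C1″–C6″).
- Isocoumarin 9 keeps the same locants for C1, C3, C4, C4a–C8a.

**Assumption.** The SMILES carries no stereodescriptor, so the hindered C1–C1′ axis is treated as configurationally undefined and no atroposelective step is planned.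

## Analysis of the target

Target 15 (C26H24O8) is a 1-aryl-2-benzylnaphthalen-3-ol: ring B carries four different groups in a row (ring C on C1, the ring D benzyl group on C2, OH on C3, H on C4), and ring A carries OMe on C5, OH on C6, OMe on C7 and H on C8. There is no stereocentre; the only stereochemical element is the C1–C1′ axis, flanked by the 2′-methoxy group, the C2 benzyl group and the peri C8–H, and the SMILES leaves it undefined. The sensitive groups are the five free phenols, among them the ring D catechol and the electron-rich naphthol, which oxidise readily in air and base; three methyl ethers must stay next to them, so the O-methyl/O–H pattern must come from the building blocks and not from a late selective demethylation. The synthesis is hard because the innate reactivity of a finished naphthol points the wrong way (electrophiles go to C4 and C8, not to C1 and C2) and because C1–C1′ is a tri-ortho-substituted biaryl bond. The first feature that invites an unusual cut is the 1,3-relation in ring B between the aryl-bearing C1 and the oxygen-bearing C3, with C4 unsubstituted: C1, C8a, C4a, C4 and C3 are the five carbon atoms of the heteroring of an isocoumarin (C1 as lactone carbonyl, O3 as ring oxygen), and C2 with its benzyl group is the α-methylene of a 2-arylethyl chain on C3. The second feature is that C8a lies para to O6: ring A together with C1 is a 4-oxy-3,5-dimethoxybenzoyl (syringate) unit in which C4a and C8 are related by symmetry and are each ortho to one methoxy group and para to the other, so C4a can be functionalised without any regiochemical question. Ring B can therefore be written by exchanging the ring oxygen of that isocoumarin for carbon C2, with ring C arriving as the nucleophile that triggers the exchange.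

## Retrosynthetic reasoning

**15 ⇒ 14.** The last operation should only unmask oxygen. The four phenols that exist before ring B is made (O6, O4′, O3″, O4″) are carried as benzyl ethers. The three methyl ethers come from the building blocks, and O3 is born free in the key step. Cutting four O–benzyl bonds leads to 14. The forward reaction is a single neutral hydrogenolysis, which avoids base and oxidants at the stage of the free catechol.

**14 ⇒ 9 + 11 (through 12 and 13).** Ring B is cut at C1=C2 and at C1–C1′.
- Cutting C1=C2 (retro-aldol condensation) gives the ring-opened diketone 13.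
- The C3 enol oxygen of 13 can be tied back to C1 once ring C is removed as the aryllithium 12, made from bromide 11. This leaves isocoumarin 9.
- These two bonds are chosen because both are hard to make on an intact naphthalene. In the forward sense the biaryl bond becomes a carbonyl addition, and the ring closure becomes an intramolecular aldol condensation pulled by aromatisation.
- The gain is large: ring C, the biaryl axis and the carbocyclic ring B appear in one operation, and 9 has one ring and one hindered bond fewer.
- The forward reaction has to add 12 only once and then close through the C2 enolate.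

**9 ⇒ 3 + 7 (through 8).** The lactone C1–O bond and the C4–C4a bond are cut.
- C4–C4a is chosen because C4a is the position of the syringate ring where a halogen goes by innate reactivity.
- C4 is the unhindered methyl carbon of ketone 7.
- The forward reaction is a palladium-catalysed ketone α-arylation to keto ester 8, whose enol oxygen then closes on the neighbouring ester.
- An alkyne-based entry to 9 is avoided on purpose. The methoxy groups on C5 and C7 would polarise an arylalkyne so that oxygen attacks C4 instead of C3.

**3 ⇒ 2 ⇒ 1.** The C–Br bond and the O6–benzyl bond are cut. This leads to methyl syringate 1, which already holds the C5/C7 methoxy groups, O6 and C1. Symmetry makes the bromination of 2 unambiguous.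

**7 ⇒ 4 + 5 (through 6).** The C2–CH2(ring D) bond is cut. The forward reaction is alkylation of the enolate of 5 by benzylic chloride 4, and the intermediate 6 then loses one acetyl group. This gives the methyl ketone in one operation without a reduction that would endanger the benzyl ethers.

**11 ⇒ 10.** The O4′–benzyl bond is cut. Phenol 10 already has bromine at C1′, ortho to the methoxy group and para to the hydroxyl group.

## Alternatives that were turned down

Alternative 1: the textbook cut of C1–C1′ by Suzuki–Miyaura coupling of 1-bromonaphthalene A1 with boronic acid A2, followed by hydrogenolysis.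
- The halogen has to sit on C1 and the benzyl group on C2. An O3-substituted naphthalene directs electrophiles to C4, and the ring A methoxy groups direct them to C8.
- A1 therefore cannot be made by decorating a simple naphthol. It needs its own de novo construction of ring B.
- The coupling would then add a tri-ortho-substituted biaryl formation on top of that work, so the disconnection removes ring C but none of the real difficulty.

Alternative 2: C1–C8a and C2–C3 in one cationic [4+2] benzannulation. Acid chloride A3 acylates the benzyl-bearing carbon of 1,3-diarylpropyne A4 under a strong Lewis acid, and the aryl-stabilised vinyl cation at C1 closes on ring A. The alkyne polarity fits the target, but the route was turned down for four structural reasons.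
- The closure must occur at C8a, which is only para to O6 and meta to both methoxy groups, while the doubly activated C8 stays free for intermolecular acylation.
- The linear vinyl cation is equally within reach of ring D, so a five-membered closure competes.
- A donor protecting group on O6 and the benzyl ethers would not survive the Lewis acid.
- A3 has the unsymmetrical 2,3,4-trioxygenated pattern, which costs about five steps, whereas the syringate pattern is bought.

Alternative 3: C1–C8a and C4–C4a by a Diels–Alder reaction between the aryne released from silyl triflate A5 and 2-pyranone A6, followed by decarboxylative aromatisation.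
- The polarities are mismatched. The nucleophilic diene terminus of A6 is the CH next to the oxygen-bearing carbon (the future C4).
- The electrophilic aryne carbon is the one remote from the C5 methoxy group (the future C8a).
- The electronically preferred pairing therefore joins C4 to C8a, the reverse of what the target needs. Sterics pull the other way, so no clean orientation can be argued.
- Both A5 and A6 are multi-step compounds.

Key step: step 6

## Steps

Step 1
Reactants: 1 methyl 4-hydroxy-3,5-dimethoxybenzoate (methyl syringate)
Product: 2 methyl 4-(benzyloxy)-3,5-dimethoxybenzoate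
Conditions: BnBr, K2CO3, DMF, 60 °C
Reagents that add atoms: benzyl bromide, BrCc1ccccc1
Why: Williamson ether synthesis on the only acidic OH; the benzyl ether withstands bromination, palladium catalysis, aryllithium and methoxide and leaves at the end together with the other three.

Step 2
Reactants: 2 methyl 4-(benzyloxy)-3,5-dimethoxybenzoate
Product: 3 methyl 4-(benzyloxy)-2-bromo-3,5-dimethoxybenzoate
Conditions: NBS (1.0 equiv), MeCN, 0 °C to rt, dark
Reagents that add atoms: N-bromosuccinimide, O=C1CCC(=O)N1Br
Why: Electrophilic aromatic bromination; the two free ring positions of 2 are equivalent by symmetry and each is ortho to one methoxy group and para to the other, so only 3 can form, and the ester together with the first bromine slows a second bromination.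

Step 3
Reactants: 4 3,4-bis(benzyloxy)benzyl chloride; 5 pentane-2,4-dione
Product: 7 4-[3,4-bis(benzyloxy)phenyl]butan-2-one, via alkylated diketone 6 (not isolated)
Conditions: K2CO3, NaI (cat.), DMF, 50 °C; then EtOH, reflux
Reagents that add atoms: none
Why: C-Alkylation of the enolate of 5 by the reactive benzylic chloride, then retro-Claisen deacetylation of 6 by ethanolic carbonate (alkylation–cleavage synthesis of methyl ketones); the aprotic first stage avoids solvolysis of 4, and no reduction touches the benzyl ethers.

Step 4
Reactants: 3 methyl 4-(benzyloxy)-2-bromo-3,5-dimethoxybenzoate; 7 4-[3,4-bis(benzyloxy)phenyl]butan-2-one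
Product: 9 6-(benzyloxy)-3-{2-[3,4-bis(benzyloxy)phenyl]ethyl}-5,7-dimethoxy-1H-isochromen-1-one, via keto ester 8 (not isolated)
Conditions: Pd2(dba)3 (cat.), XPhos (cat.), K3PO4, toluene, 100 °C; then CSA (cat.), 5 Å MS, toluene, reflux
Reagents that add atoms: none
Why: Palladium-catalysed ketone α-arylation (Buchwald–Hartwig type): the bulky biarylphosphine lets zerovalent palladium insert into the di-ortho-substituted C–Br bond, and the crowded arylpalladium enolate couples at the methyl carbon of 7 and not at its methylene. The acidic benzylic ketone 8 then closes through its enol oxygen on the neighbouring ester (enol lactonisation), completed by catalytic acid with removal of methanol.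

Step 5
Reactants: 10 4-bromo-3-methoxyphenol
Product: 11 4-(benzyloxy)-1-bromo-2-methoxybenzene
Conditions: BnBr, K2CO3, acetone, reflux
Reagents that add atoms: benzyl bromide, BrCc1ccccc1
Why: Williamson ether synthesis; it removes the acidic proton before the halogen–lithium exchange and uses the same protecting group as on the other phenols.

Step 6
Reactants: 11 4-(benzyloxy)-1-bromo-2-methoxybenzene; 9 6-(benzyloxy)-3-{2-[3,4-bis(benzyloxy)phenyl]ethyl}-5,7-dimethoxy-1H-isochromen-1-one
Product: 14 7-(benzyloxy)-4-[4-(benzyloxy)-2-methoxyphenyl]-3-[3,4-bis(benzyloxy)benzyl]-6,8-dimethoxynaphthalen-2-ol, via aryllithium 12 (not isolated), via ring-opened diketone 13 (not isolated)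
Conditions: 11, n-BuLi, THF, −78 °C; cannulated into 9, THF, −78 °C; then NaOMe, MeOH, −78 to 60 °C, argon; aq. HCl quench
Reagents that add atoms: none
Why: Bromine–lithium exchange gives 12, which adds 1,2 to the lactone carbonyl C1 of 9 (the only free carbonyl, since the C3 ketone is masked as its enol ester), so the hindered C1–C1′ bond forms as a carbonyl addition instead of a tri-ortho-substituted cross-coupling. Collapse of the tetrahedral alkoxide expels the ring oxygen as the C3 enolate, which opens the heteroring to 13 and makes the former ring oxygen the future C3 hydroxyl. Under methoxide the C4 and C2 enolates equilibrate, and only the C2 enolate has a productive partner: it attacks the diaryl ketone C1 in a 6-(enolexo)-exo-trig aldol closure, whereas attack from C4 would need a four-membered ring. E1cB dehydration and enolisation of the C4 methylene give the naphtholate, an irreversible aromatisation that drains all preceding equilibria. The closest known reaction types are the addition of aryl Grignard or aryllithium reagents to isocoumarins on the way to 1-aryl-2-benzopyrylium salts, and the base-induced recyclisation of 1-aryl-3-alkyl-2-benzopyrylium salts through their 1,5-diketone pseudobases into 4-aryl-2-naphthols. No stereocentre is formed and the C1–C1′ axis arises without control. The step needs single addition, secured by inverse addition at −78 °C, by the persistence of the lithium hemiketal alkoxide and by the shielding of the diaryl ketone. It also needs clean closure, secured because rings C and D and all benzyl and methyl ethers are inert to base.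

Step 7
Reactants: 14 7-(benzyloxy)-4-[4-(benzyloxy)-2-methoxyphenyl]-3-[3,4-bis(benzyloxy)benzyl]-6,8-dimethoxynaphthalen-2-ol
Product: 15 4-(4-hydroxy-2-methoxyphenyl)-3-(3,4-dihydroxybenzyl)-6,8-dimethoxynaphthalene-2,7-diol (target CNP0000244.0)
Conditions: H2 (1 atm), Pd/C (10 wt %), THF–MeOH, rt; filtration and concentration under argon
Reagents that add atoms: none
Why: Catalytic hydrogenolysis of four aryl benzyl ethers under neutral conditions; the methyl ethers, the diarylmethane CH2 and the naphthalene core are not touched at ambient pressure, and the reducing medium protects the liberated catechol.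

## Compound list

1 | methyl 4-hydroxy-3,5-dimethoxybenzoate (methyl syringate) | COC(=O)c1cc(OC)c(O)c(OC)c1 | starting material
2 | methyl 4-(benzyloxy)-3,5-dimethoxybenzoate | COC(=O)c1cc(OC)c(OCc2ccccc2)c(OC)c1 | intermediate
3 | methyl 4-(benzyloxy)-2-bromo-3,5-dimethoxybenzoate | COC(=O)c1cc(OC)c(OCc2ccccc2)c(OC)c1Br | intermediate
4 | 3,4-bis(benzyloxy)benzyl chloride | ClCc1ccc(OCc2ccccc2)c(OCc2ccccc2)c1 | starting material
5 | pentane-2,4-dione | CC(=O)CC(C)=O | starting material
6 | 3-[3,4-bis(benzyloxy)benzyl]pentane-2,4-dione (not isolated) | CC(=O)C(Cc1ccc(OCc2ccccc2)c(OCc2ccccc2)c1)C(C)=O | intermediate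
7 | 4-[3,4-bis(benzyloxy)phenyl]butan-2-one | CC(=O)CCc1ccc(OCc2ccccc2)c(OCc2ccccc2)c1 | intermediate
8 | methyl 4-(benzyloxy)-2-{4-[3,4-bis(benzyloxy)phenyl]-2-oxobutyl}-3,5-dimethoxybenzoate (not isolated) | COC(=O)c1cc(OC)c(OCc2ccccc2)c(OC)c1CC(=O)CCc1ccc(OCc2ccccc2)c(OCc2ccccc2)c1 | intermediate
9 | 6-(benzyloxy)-3-{2-[3,4-bis(benzyloxy)phenyl]ethyl}-5,7-dimethoxy-1H-isochromen-1-one | O=C1OC(CCc2ccc(OCc3ccccc3)c(OCc3ccccc3)c2)=Cc2c(OC)c(OCc3ccccc3)c(OC)cc12 | intermediate
10 | 4-bromo-3-methoxyphenol | COc1cc(O)ccc1Br | starting material
11 | 4-(benzyloxy)-1-bromo-2-methoxybenzene | COc1cc(OCc2ccccc2)ccc1Br | intermediate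
12 | [4-(benzyloxy)-2-methoxyphenyl]lithium (not isolated) | COc1cc(OCc2ccccc2)ccc1[Li] | intermediate
13 | 1-{3-(benzyloxy)-6-[4-(benzyloxy)-2-methoxybenzoyl]-2,4-dimethoxyphenyl}-4-[3,4-bis(benzyloxy)phenyl]butan-2-one (not isolated) | COc1cc(OCc2ccccc2)ccc1C(=O)c1cc(OC)c(OCc2ccccc2)c(OC)c1CC(=O)CCc1ccc(OCc2ccccc2)c(OCc2ccccc2)c1 | intermediate
14 | 7-(benzyloxy)-4-[4-(benzyloxy)-2-methoxyphenyl]-3-[3,4-bis(benzyloxy)benzyl]-6,8-dimethoxynaphthalen-2-ol | COc1cc(OCc2ccccc2)ccc1-c1c(Cc2ccc(OCc3ccccc3)c(OCc3ccccc3)c2)c(O)cc2c(OC)c(OCc3ccccc3)c(OC)cc12 | intermediate
15 | 4-(4-hydroxy-2-methoxyphenyl)-3-(3,4-dihydroxybenzyl)-6,8-dimethoxynaphthalene-2,7-diol (CNP0000244.0) | COc1cc(O)ccc1-c1c(Cc2ccc(O)c(O)c2)c(O)cc2c(OC)c(O)c(OC)cc12 | target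

## Step count and least certain steps

Total step count: 7. Longest linear sequence: 5 steps (steps 1, 2, 4, 6, 7).

**Step 6 (key step).**
- What may go wrong: a second addition of 12 if the tetrahedral alkoxide collapses early and unveils the ketone; competing deprotonation of the allylic CH2 on C3 of 9; or stalling at the ring-opened diketone or cyclic hemiketal stage, because the C2 enolate is the minor one and the diaryl ketone is hindered and electron-rich.
- Fallback: it changes the order of events to ring closure on the ester first and biaryl bond by cross-coupling afterwards. It sets out from 9 and comes back to the route at 14.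
- Heating 9 with NaOMe in MeOH opens the lactone to the enolate of 8. Its C2 carbanion closes on the far less hindered ester (Dieckmann-type condensation) to give the naphthalene-1,3-diol F1.
- The less hindered 3-OH is silylated with TIPSCl and imidazole to the 3-O-triisopropylsilyl ether F2.
- The peri-flanked 1-OH is converted with Tf2O and pyridine into the 1-triflate F3.
- Suzuki–Miyaura coupling (Pd(OAc)2, SPhos, K3PO4, toluene–water) with the pinacol boronate F4, made from 12 and 2-isopropoxy-4,4,5,5-tetramethyl-1,3,2-dioxaborolane, gives the silyl-protected biaryl F5. TBAF then releases 14 from F5.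

**Step 4.**
- What may go wrong: slow oxidative addition and hydrodebromination at the di-ortho-substituted, electron-rich bromide; base-induced self-condensation of 7; and premature Dieckmann closure of 8 before the enol lactone forms.
- Fallback: it builds C4–C4a as an sp2–sp bond and sets the C3 oxygen by hydroboration. It sets out from 4 and 3 and comes back to the route at 8, which is lactonised to 9 as in step 4.
- Chloride 4 is alkylated with lithiated 1-(trimethylsilyl)propyne to the silyl alkyne F6, and K2CO3 in MeOH gives the terminal alkyne F7.
- Copper-free Sonogashira coupling with 3 (PdCl2(MeCN)2, XPhos, Cs2CO3, MeCN) gives the alkynylbenzoate F8.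
- Hydroboration with dicyclohexylborane should place boron on C3. That carbon is remote from the crowded ring and is made electron-rich by the C5 and C7 methoxy groups. Oxidation with NaBO3 then gives 8.
- A π-acid or Brønsted acid cyclisation of F8 is not used, because the same polarisation would steer oxygen to C4.

**Step 7.**
- What may go wrong: air oxidation of the liberated catechol and naphthol during filtration and chromatography, and slow cleavage of the benzyl ether on O6 between two methoxy groups.
- Fallback: it replaces hydrogenolysis by Lewis acid debenzylation and isolates a stable derivative. It sets out from 14 and comes back at 15.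
- BCl3 with pentamethylbenzene in CH2Cl2 at −78 °C removes the benzyl groups.
- The crude pentaphenol is acetylated at once (Ac2O, pyridine) to the pentaacetate F9, which can be purified in air.
- Degassed HCl in MeOH then cleaves the acetates under acidic, non-oxidising conditions to give 15.

## Further compounds

F1 | step 6 | 6-(benzyloxy)-2-[3,4-bis(benzyloxy)benzyl]-5,7-dimethoxynaphthalene-1,3-diol | Oc1c(Cc2ccc(OCc3ccccc3)c(OCc3ccccc3)c2)c(O)cc2c(OC)c(OCc3ccccc3)c(OC)cc12
F2 | step 6 | 6-(benzyloxy)-2-[3,4-bis(benzyloxy)benzyl]-5,7-dimethoxy-3-[(triisopropylsilyl)oxy]naphthalen-1-ol | Oc1c(Cc2ccc(OCc3ccccc3)c(OCc3ccccc3)c2)c(O[Si](C(C)C)(C(C)C)C(C)C)cc2c(OC)c(OCc3ccccc3)c(OC)cc12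
F3 | step 6 | 6-(benzyloxy)-2-[3,4-bis(benzyloxy)benzyl]-5,7-dimethoxy-3-[(triisopropylsilyl)oxy]naphthalen-1-yl trifluoromethanesulfonate | O=S(=O)(Oc1c(Cc2ccc(OCc3ccccc3)c(OCc3ccccc3)c2)c(O[Si](C(C)C)(C(C)C)C(C)C)cc2c(OC)c(OCc3ccccc3)c(OC)cc12)C(F)(F)F
F4 | step 6 | 2-[4-(benzyloxy)-2-methoxyphenyl]-4,4,5,5-tetramethyl-1,3,2-dioxaborolane | COc1cc(OCc2ccccc2)ccc1B1OC(C)(C)C(C)(C)O1
F5 | step 6 | {[7-(benzyloxy)-4-[4-(benzyloxy)-2-methoxyphenyl]-3-[3,4-bis(benzyloxy)benzyl]-6,8-dimethoxynaphthalen-2-yl]oxy}triisopropylsilane | COc1cc(OCc2ccccc2)ccc1-c1c(Cc2ccc(OCc3ccccc3)c(OCc3ccccc3)c2)c(O[Si](C(C)C)(C(C)C)C(C)C)cc2c(OC)c(OCc3ccccc3)c(OC)cc12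
F6 | step 4 | {4-[3,4-bis(benzyloxy)phenyl]but-1-yn-1-yl}trimethylsilane | C[Si](C)(C)C#CCCc1ccc(OCc2ccccc2)c(OCc2ccccc2)c1
F7 | step 4 | 1,2-bis(benzyloxy)-4-(but-3-yn-1-yl)benzene | C#CCCc1ccc(OCc2ccccc2)c(OCc2ccccc2)c1
F8 | step 4 | methyl 4-(benzyloxy)-2-{4-[3,4-bis(benzyloxy)phenyl]but-1-yn-1-yl}-3,5-dimethoxybenzoate | COC(=O)c1cc(OC)c(OCc2ccccc2)c(OC)c1C#CCCc1ccc(OCc2ccccc2)c(OCc2ccccc2)c1
F9 | step 7 | penta-O-acetyl derivative of 15 | COc1cc(OC(C)=O)ccc1-c1c(Cc2ccc(OC(C)=O)c(OC(C)=O)c2)c(OC(C)=O)cc2c(OC)c(OC(C)=O)c(OC)cc12
A1 | alternative 1 | 3,6-bis(benzyloxy)-2-[3,4-bis(benzyloxy)benzyl]-1-bromo-5,7-dimethoxynaphthalene | Brc1c(Cc2ccc(OCc3ccccc3)c(OCc3ccccc3)c2)c(OCc2ccccc2)cc2c(OC)c(OCc3ccccc3)c(OC)cc12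
A2 | alternative 1 | [4-(benzyloxy)-2-methoxyphenyl]boronic acid | COc1cc(OCc2ccccc2)ccc1B(O)O
A3 | alternative 2 | 2-[3-(benzyloxy)-2,4-dimethoxyphenyl]acetyl chloride | O=C(Cl)Cc1ccc(OC)c(OCc2ccccc2)c1OC
A4 | alternative 2 | 4-(benzyloxy)-1-{3-[3,4-bis(benzyloxy)phenyl]prop-1-yn-1-yl}-2-methoxybenzene | COc1cc(OCc2ccccc2)ccc1C#CCc1ccc(OCc2ccccc2)c(OCc2ccccc2)c1
A5 | alternative 3 | 4-(benzyloxy)-3,5-dimethoxy-2-(trimethylsilyl)phenyl trifluoromethanesulfonate | COc1cc(OS(=O)(=O)C(F)(F)F)c([Si](C)(C)C)c(OC)c1OCc1ccccc1
A6 | alternative 3 | 4-(benzyloxy)-6-[4-(benzyloxy)-2-methoxyphenyl]-5-[3,4-bis(benzyloxy)benzyl]-2H-pyran-2-one | O=C1C=C(OCc2ccccc2)C(Cc2ccc(OCc3ccccc3)c(OCc3ccccc3)c2)=C(c2ccc(OCc3ccccc3)cc2OC)O1
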